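**Strategy**

The route rests on disconnecting the C3–C4 bond of ring C. Because the ketone carbon C4 sits on ring A between the C5 hydroxyl and the O1-bearing carbon C8a, and C2 carries both O1 and ring B next to the C3 methylene, ring C can be read as a formyl group on ring A added across an aryl 1-arylvinyl ether. A rhodium-catalysed enantioselective intramolecular hydroacylation therefore closes ring C, forms C3–C4 and sets C2 in one operation. Its precursor is the fully assembled salicylaldehyde 16: side chain at C6, silyl ethers at O7, O4' and the tertiary alcohol, free C5 hydroxyl, and the 1-arylvinyl group on the less hindered ortho oxygen.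

Key step: step 11

**Remarks on the chemistry**

- Flavanone numbering (O1, C2–C4, C4a, C5–C8, C8a, ring B primed) is used for the ring atoms throughout.
- The sense of induction of the bisphosphine in step 11 cannot be predicted, so the enantiomer of DTBM-SEGPHOS that leads to the (2S) product is assigned by a ligand screen.
- O7 carries a triisopropylsilyl group: this silyl ether lies para to the formyl group and must survive carbonate and phenoxides in step 10.
- The C5 hydroxyl is kept free and un-ionised. It cannot bind rhodium while ring C closes, because the metal must sit on the O1 side of the acyl group; its role is the hydrogen bond to the carbonyl oxygen, which turns the formyl C–H toward the vinyl ether.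
- Compound 16 is an acid-labile enol ether and is handled with triethylamine-deactivated silica and base-washed glassware.

**Route**

Step 1
Reactants: 1 geranyl acetate
Product: 2 (E)-5-(3,3-dimethyloxiran-2-yl)-3-methylpent-2-en-1-yl acetate (racemic 6,7-epoxygeranyl acetate)
Conditions: mCPBA (1.05 equiv), NaHCO3, CH2Cl2, 0 °C
Reagents that add atoms: mCPBA, O=C(OO)c1cccc(Cl)c1
Why: Prilezhaev epoxidation: the electron-rich terminal trisubstituted alkene reacts faster than the 2,3-alkene, which the allylic acetate deactivates, and the new stereocenter (racemic) is erased in step 2.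

Step 2
Reactants: 2 racemic 6,7-epoxygeranyl acetate
Product: 5 (2E,5E)-7-hydroxy-3,7-dimethylocta-2,5-dien-1-yl acetate, via hydroxy selenide 3 (not isolated), via selenoxide 4 (not isolated)
Conditions: PhSeSePh (0.6 equiv), NaBH4, EtOH, 0 °C → rt; then 30% H2O2, THF, 0 °C → rt
Reagents that add atoms: none
Why: Epoxide-to-allylic-alcohol transposition by selenide opening and selenoxide syn-elimination: benzeneselenolate attacks the secondary epoxide carbon by SN2, and after oxidation the selenoxide can eliminate only toward C5 because C7 bears no hydrogen, which should give the E-configured 5,6-alkene next to the tertiary alcohol.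

Step 3
Reactants: 5 (2E,5E)-7-hydroxy-3,7-dimethylocta-2,5-dien-1-yl acetate
Product: 6 (2E,5E)-3,7-dimethyl-7-(triethylsilyloxy)octa-2,5-dien-1-yl acetate
Conditions: TESOTf, 2,6-lutidine, CH2Cl2, −78 → 0 °C
Reagents that add atoms: triethylsilyl triflate, CC[Si](CC)(CC)OS(=O)(=O)C(F)(F)F
Why: Silylation of a hindered tertiary alcohol needs the silyl triflate with a hindered pyridine base, conditions that leave the allylic acetate and both alkenes untouched.

Step 4
Reactants: 6 (2E,5E)-3,7-dimethyl-7-(triethylsilyloxy)octa-2,5-dien-1-yl acetate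
Product: 7 (2E,5E)-3,7-dimethyl-7-(triethylsilyloxy)octa-2,5-dien-1-ol
Conditions: K2CO3 (0.2 equiv), MeOH, 0 °C → rt
Reagents that add atoms: none
Why: Base-catalysed transesterification (methanolysis) removes the primary acetate, while the tertiary triethylsilyl ether is stable to K2CO3 in methanol.

Step 5
Reactants: 7 (2E,5E)-3,7-dimethyl-7-(triethylsilyloxy)octa-2,5-dien-1-ol
Product: 9 (2E,5E)-1-bromo-3,7-dimethyl-7-(triethylsilyloxy)octa-2,5-diene, via allylic mesylate 8 (not isolated)
Conditions: MsCl, Et3N, THF, −40 °C; then LiBr, THF, 0 °C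
Reagents that add atoms: lithium bromide, [Li+].[Br-]
Why: Mesylation followed by SN2 displacement with bromide (Finkelstein-type) converts the primary allylic alcohol into the bromide without acid, so the tertiary allylic silyl ether and the E geometry of the 2,3-alkene are kept.

Step 6
Reactants: 9 (2E,5E)-1-bromo-3,7-dimethyl-7-(triethylsilyloxy)octa-2,5-diene; 10 2,4,6-trihydroxybenzaldehyde
Product: 11 2,4,6-trihydroxy-3-[(2E,5E)-3,7-dimethyl-7-(triethylsilyloxy)octa-2,5-dien-1-yl]benzaldehyde
Conditions: 10 (3 equiv), DBU (3 equiv), THF, 0 °C → rt, slow addition of 9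
Reagents that add atoms: none
Why: C-Alkylation of the ambident phloroglucinol-type phenoxide with a primary allylic bromide (SN2, geometry retained), the reaction type used for C-prenylation and C-geranylation of acylphloroglucinols; the symmetry of 10 allows only one mono-C-alkylated product and its excess suppresses dialkylation.

Step 7
Reactants: 11 2,4,6-trihydroxy-3-[(2E,5E)-3,7-dimethyl-7-(triethylsilyloxy)octa-2,5-dien-1-yl]benzaldehyde
Product: 12 2,6-dihydroxy-3-[(2E,5E)-3,7-dimethyl-7-(triethylsilyloxy)octa-2,5-dien-1-yl]-4-(triisopropylsilyloxy)benzaldehyde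
Conditions: TIPSCl (1.05 equiv), imidazole, CH2Cl2, −20 → 0 °C
Reagents that add atoms: triisopropylsilyl chloride, CC(C)[Si](Cl)(C(C)C)C(C)C
Why: Regioselective silylation: the hydroxyl para to the formyl group is the most acidic and the only one that cannot hydrogen-bond to the carbonyl, so one equivalent of the bulky silyl chloride should take it and leave both ortho hydroxyls free.

Step 8
Reactants: 13 acetovanillone
Product: 14 1-[4-(tert-butyldimethylsilyloxy)-3-methoxyphenyl]ethan-1-one
Conditions: TBSCl, imidazole, DMF, rt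
Reagents that add atoms: tert-butyldimethylsilyl chloride, CC(C)(C)[Si](C)(C)Cl
Why: Standard silylation of a phenol with a silyl chloride and imidazole.

Step 9
Reactants: 14 1-[4-(tert-butyldimethylsilyloxy)-3-methoxyphenyl]ethan-1-one
Product: 15 tert-butyl[4-(1-bromoethenyl)-2-methoxyphenoxy]dimethylsilane
Conditions: (PhO)3P, Br2, Et3N, CH2Cl2, −60 °C → rt
Reagents that add atoms: bromine, BrBr
Why: Conversion of an enolisable aryl methyl ketone into the 1-bromovinylarene with the triphenyl phosphite–bromine reagent, by O-phosphonium activation of the enol form, bromide attack and elimination, under amine buffering that protects the aryl silyl ether.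

Step 10
Reactants: 12 2,6-dihydroxy-3-[(2E,5E)-3,7-dimethyl-7-(triethylsilyloxy)octa-2,5-dien-1-yl]-4-(triisopropylsilyloxy)benzaldehyde; 15 tert-butyl[4-(1-bromoethenyl)-2-methoxyphenoxy]dimethylsilane
Product: 16 2-({1-[4-(tert-butyldimethylsilyloxy)-3-methoxyphenyl]ethenyl}oxy)-6-hydroxy-5-[(2E,5E)-3,7-dimethyl-7-(triethylsilyloxy)octa-2,5-dien-1-yl]-4-(triisopropylsilyloxy)benzaldehyde
Conditions: 15 (1.5 equiv), CuI (10 mol%), N,N-dimethylglycine hydrochloride (30 mol%), Cs2CO3, 1,4-dioxane, 80–90 °C
Reagents that add atoms: none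
Why: Ullmann-type copper-catalysed C–O coupling of a phenol with a vinyl bromide: the hydroxyl between the side chain and the formyl group is doubly ortho-substituted and should stay untouched, so coupling occurs at the hydroxyl with a free ortho position, and a tertiary amino acid ligand is chosen because it cannot condense with the aldehyde.

Step 11
Reactants: 16 2-({1-[4-(tert-butyldimethylsilyloxy)-3-methoxyphenyl]ethenyl}oxy)-6-hydroxy-5-[(2E,5E)-3,7-dimethyl-7-(triethylsilyloxy)octa-2,5-dien-1-yl]-4-(triisopropylsilyloxy)benzaldehyde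
Product: 17 (2S)-2-[4-(tert-butyldimethylsilyloxy)-3-methoxyphenyl]-5-hydroxy-6-[(2E,5E)-3,7-dimethyl-7-(triethylsilyloxy)octa-2,5-dien-1-yl]-7-(triisopropylsilyloxy)-2,3-dihydro-4H-chromen-4-one
Conditions: [Rh(cod)2]BF4 (5 mol%), DTBM-SEGPHOS (6 mol%, using the enantiomer that gives (2S)-17), 2,6-di-tert-butyl-4-methylpyridine (10 mol%), 1,2-dichloroethane (0.02 M), 50 °C
Reagents that add atoms: none
Why: Proposed new method: cationic monovalent rhodium should insert into the formyl C–H bond of 16, whose C5–OH···O=C hydrogen bond keeps that hydrogen on the O1 side, to give an acyl hydride of trivalent rhodium to which the tethered vinyl ether binds; hydride then migrates to C2, leaving a primary alkyl at C3 in a seven-membered rhodacycle, and reductive elimination forms C3–C4. The closest known reaction type is the enantioselective rhodium-catalysed intramolecular hydroacylation of 2-(1-arylvinyl)benzaldehydes to 3-arylindanones, of ortho-allylbenzaldehydes to tetralones and of N-vinylindole-2-carbaldehydes, together with the hydroacylation of alkenes by salicylaldehydes; an aryl 1-arylvinyl ether closing to a chroman-4-one has not been shown. Ring C closes in the 6-endo-trig mode. C2 is set when hydride is delivered to one enantiotopic face of the 1,1-disubstituted alkene inside the chiral pocket of the axially chiral bisphosphine, so the ligand alone controls it. The step needs endo over 5-exo regioselectivity, which the 1,1-disubstitution should secure because the exo path requires a tertiary alkyl rhodium and reductive elimination to a quaternary centre, and chemoselectivity over the side-chain alkenes, which are trisubstituted or hindered disubstituted and cannot chelate. No base is present, so the new flavanone cannot open to the chalcone, and the hindered pyridine only scavenges acid that would hydrolyse the enol ether.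

Step 12
Reactants: 17 (2S)-2-[4-(tert-butyldimethylsilyloxy)-3-methoxyphenyl]-5-hydroxy-6-[(2E,5E)-3,7-dimethyl-7-(triethylsilyloxy)octa-2,5-dien-1-yl]-7-(triisopropylsilyloxy)-2,3-dihydro-4H-chromen-4-one
Product: 18 tomentodiplacone B, (2S)-5,7-dihydroxy-2-(4-hydroxy-3-methoxyphenyl)-6-[(2E,5E)-7-hydroxy-3,7-dimethylocta-2,5-dien-1-yl]-2,3-dihydro-4H-chromen-4-one
Conditions: HF·pyridine, pyridine, THF, 0 °C → rt
Reagents that add atoms: none
Why: Fluoride-mediated desilylation under buffered, non-basic conditions should cleave the two aryl silyl ethers and the tertiary triethylsilyl ether while the flavanone, which opens and racemises under base, and the tertiary allylic alcohol stay intact.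

**Compound list**

1 | geranyl acetate | CC(=O)OC/C=C(\C)CCC=C(C)C | starting material
2 | (E)-5-(3,3-dimethyloxiran-2-yl)-3-methylpent-2-en-1-yl acetate (racemic) | CC(=O)OC/C=C(\C)CCC1OC1(C)C | intermediate
3 | (E)-7-hydroxy-3,7-dimethyl-6-(phenylselanyl)oct-2-en-1-yl acetate (racemic, not isolated) | CC(=O)OC/C=C(\C)CCC([Se]c1ccccc1)C(C)(C)O | intermediate
4 | (E)-7-hydroxy-3,7-dimethyl-6-(phenylseleninyl)oct-2-en-1-yl acetate (selenoxide, not isolated) | CC(=O)OC/C=C(\C)CCC([Se](=O)c1ccccc1)C(C)(C)O | intermediate
5 | (2E,5E)-7-hydroxy-3,7-dimethylocta-2,5-dien-1-yl acetate | CC(=O)OC/C=C(\C)C/C=C/C(C)(C)O | intermediate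
6 | (2E,5E)-3,7-dimethyl-7-(triethylsilyloxy)octa-2,5-dien-1-yl acetate | CC(=O)OC/C=C(\C)C/C=C/C(C)(C)O[Si](CC)(CC)CC | intermediate
7 | (2E,5E)-3,7-dimethyl-7-(triethylsilyloxy)octa-2,5-dien-1-ol | OC/C=C(\C)C/C=C/C(C)(C)O[Si](CC)(CC)CC | intermediate
8 | (2E,5E)-3,7-dimethyl-7-(triethylsilyloxy)octa-2,5-dien-1-yl methanesulfonate (not isolated) | CS(=O)(=O)OC/C=C(\C)C/C=C/C(C)(C)O[Si](CC)(CC)CC | intermediate
9 | (2E,5E)-1-bromo-3,7-dimethyl-7-(triethylsilyloxy)octa-2,5-diene | BrC/C=C(\C)C/C=C/C(C)(C)O[Si](CC)(CC)CC | intermediate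
10 | 2,4,6-trihydroxybenzaldehyde | O=Cc1c(O)cc(O)cc1O | starting material
11 | 2,4,6-trihydroxy-3-[(2E,5E)-3,7-dimethyl-7-(triethylsilyloxy)octa-2,5-dien-1-yl]benzaldehyde | O=Cc1c(O)cc(O)c(C/C=C(\C)C/C=C/C(C)(C)O[Si](CC)(CC)CC)c1O | intermediate
12 | 2,6-dihydroxy-3-[(2E,5E)-3,7-dimethyl-7-(triethylsilyloxy)octa-2,5-dien-1-yl]-4-(triisopropylsilyloxy)benzaldehyde | O=Cc1c(O)cc(O[Si](C(C)C)(C(C)C)C(C)C)c(C/C=C(\C)C/C=C/C(C)(C)O[Si](CC)(CC)CC)c1O | intermediate
13 | acetovanillone | CC(=O)c1ccc(O)c(OC)c1 | starting material
14 | 1-[4-(tert-butyldimethylsilyloxy)-3-methoxyphenyl]ethan-1-one | CC(=O)c1ccc(O[Si](C)(C)C(C)(C)C)c(OC)c1 | intermediate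
15 | tert-butyl[4-(1-bromoethenyl)-2-methoxyphenoxy]dimethylsilane | C=C(Br)c1ccc(O[Si](C)(C)C(C)(C)C)c(OC)c1 | intermediate
16 | 2-({1-[4-(tert-butyldimethylsilyloxy)-3-methoxyphenyl]ethenyl}oxy)-6-hydroxy-5-[(2E,5E)-3,7-dimethyl-7-(triethylsilyloxy)octa-2,5-dien-1-yl]-4-(triisopropylsilyloxy)benzaldehyde | C=C(Oc1cc(O[Si](C(C)C)(C(C)C)C(C)C)c(C/C=C(\C)C/C=C/C(C)(C)O[Si](CC)(CC)CC)c(O)c1C=O)c1ccc(O[Si](C)(C)C(C)(C)C)c(OC)c1 | intermediate
17 | (2S)-2-[4-(tert-butyldimethylsilyloxy)-3-methoxyphenyl]-5-hydroxy-6-[(2E,5E)-3,7-dimethyl-7-(triethylsilyloxy)octa-2,5-dien-1-yl]-7-(triisopropylsilyloxy)-2,3-dihydro-4H-chromen-4-one | COc1cc([C@@H]2CC(=O)c3c(cc(O[Si](C(C)C)(C(C)C)C(C)C)c(C/C=C(\C)C/C=C/C(C)(C)O[Si](CC)(CC)CC)c3O)O2)ccc1O[Si](C)(C)C(C)(C)C | intermediate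
18 | tomentodiplacone B | COc1cc([C@@H]2CC(=O)c3c(cc(O)c(C/C=C(\C)C/C=C/C(C)(C)O)c3O)O2)ccc1O | target

**Step count**

Total steps: 12. Longest linear sequence: 10 steps (steps 1–7, 10, 11 and 12, from geranyl acetate).

**Steps most likely to fail**

1. Step 11 (Proposed new method). What may go wrong: hydride transfer with the opposite regiochemistry (5-exo closure), decarbonylation of the acyl rhodium hydride, slow turnover, or poor discrimination of the alkene faces.
Fallback, known chemistry, setting out from 14 and 12 and coming back at 17. Ketone 14 is α-brominated (PhNMe3Br3, THF, 0 °C) to 2-bromo-1-[4-(tert-butyldimethylsilyloxy)-3-methoxyphenyl]ethan-1-one F1. Corey–Bakshi–Shibata reduction ((S)-Me-CBS, BH3·SMe2, THF, −20 °C) should give (S)-2-bromo-1-[4-(tert-butyldimethylsilyloxy)-3-methoxyphenyl]ethan-1-ol F2. Mitsunobu etherification (PPh3, DIAD, toluene, 0 °C) at the less hindered ortho hydroxyl of 12 should proceed with inversion to the (R)-configured 2-bromo-1-arylethyl aryl ether F3, in which O1–C2 and the C2 configuration are already in place. The same C3–C4 bond is then closed by the known N-heterocyclic-carbene-catalysed intramolecular alkylation of a salicylaldehyde Breslow intermediate by a tethered alkyl halide (3-benzyl-5-(2-hydroxyethyl)-4-methylthiazolium chloride 20 mol%, Et3N, dioxane, 60 °C), which should give 17. Partial ionisation at the electron-rich benzylic carbon during the Mitsunobu step would erode the enantiomeric purity and is to be checked by chiral HPLC.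

2. Step 10. What may go wrong: loss of site selectivity between the two ortho hydroxyls, dehydrobromination of the vinyl bromide to the arylalkyne, or silyl transfer under carbonate at 80–90 °C.
Fallback, setting out from 12 and the bromo ketone F1 (made from 14 as above) and coming back at 16. NaBH4 reduction (MeOH, 0 °C) gives racemic 2-bromo-1-[4-(tert-butyldimethylsilyloxy)-3-methoxyphenyl]ethan-1-ol F4. Mitsunobu etherification with 12 (PPh3, DIAD, toluene, 0 °C) puts the 2-bromo-1-arylethyl group on the less hindered hydroxyl under neutral conditions and gives the racemic bromo ether F5. Dehydrobromination (DBU, NaI cat., MeCN, 60 °C) removes the benzylic, oxygen-activated hydrogen and should give the 1-arylvinyl ether 16.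

3. Step 6. What may go wrong: O-alkylation and dialkylation competing with mono C-alkylation, with loss of the five-step bromide.
Fallback, setting out from acetate 6 and aldehyde 10 and coming back at 11: Tsuji–Trost C-allylation (Pd(PPh3)4 5 mol%, THF, 50 °C, 10 in excess). The π-allyl complex formed from zerovalent palladium and 6 is attacked at its primary terminus by the phloroglucinol carbon, and O-allyl products re-ionise under the catalyst and funnel to the C-alkylated phenol. This variant makes steps 4 and 5 unnecessary; partial E/Z scrambling through the π-allyl intermediate must be checked.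

**Further compounds**

F1 | step 11 | 2-bromo-1-[4-(tert-butyldimethylsilyloxy)-3-methoxyphenyl]ethan-1-one | O=C(CBr)c1ccc(O[Si](C)(C)C(C)(C)C)c(OC)c1
F2 | step 11 | (S)-2-bromo-1-[4-(tert-butyldimethylsilyloxy)-3-methoxyphenyl]ethan-1-ol | O[C@H](CBr)c1ccc(O[Si](C)(C)C(C)(C)C)c(OC)c1
F3 | step 11 | 2-{(1R)-2-bromo-1-[4-(tert-butyldimethylsilyloxy)-3-methoxyphenyl]ethoxy}-6-hydroxy-5-[(2E,5E)-3,7-dimethyl-7-(triethylsilyloxy)octa-2,5-dien-1-yl]-4-(triisopropylsilyloxy)benzaldehyde | BrC[C@H](Oc1cc(O[Si](C(C)C)(C(C)C)C(C)C)c(C/C=C(\C)C/C=C/C(C)(C)O[Si](CC)(CC)CC)c(O)c1C=O)c1ccc(O[Si](C)(C)C(C)(C)C)c(OC)c1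
F4 | step 10 | racemic 2-bromo-1-[4-(tert-butyldimethylsilyloxy)-3-methoxyphenyl]ethan-1-ol | OC(CBr)c1ccc(O[Si](C)(C)C(C)(C)C)c(OC)c1
F5 | step 10 | racemic 2-{2-bromo-1-[4-(tert-butyldimethylsilyloxy)-3-methoxyphenyl]ethoxy}-6-hydroxy-5-[(2E,5E)-3,7-dimethyl-7-(triethylsilyloxy)octa-2,5-dien-1-yl]-4-(triisopropylsilyloxy)benzaldehyde | BrCC(Oc1cc(O[Si](C(C)C)(C(C)C)C(C)C)c(C/C=C(\C)C/C=C/C(C)(C)O[Si](CC)(CC)CC)c(O)c1C=O)c1ccc(O[Si](C)(C)C(C)(C)C)c(OC)c1
F0 | step 6 | none | none
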